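**Plan**
- Retrosynthesis: the interflavanyl bond C4(upper unit)–C2′(ring B of the lower unit) is cut first. This gives a flavan-4-yl cation and a dihydroflavonol, and both halves come from one protected (2R,3R)-dihydroflavonol, the upper half after reduction of C4=O.
- In that dihydroflavonol the C3–OH bond is cut next. Ring C is then opened at C2–C3 and C4–C4a in one cut, to an aryloxycarbenium ion (phenol plus galloyl aldehyde) and ethoxyacetylene as the C3–C4 unit at the ketone oxidation level.
- Enabling feature: in ring A, O1 sits on C8a next to C4a, which is para to the C7 oxygen. A cation O1=C2 is therefore a 2-oxonia-diene C2=O1–C8a=C4a. A trimethylsilyl group on C4a is a helper that directs the ring closure and carries the silicon catalyst, and it leaves in the event itself.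
- Forward: ring C is built onto the finished rings A and B (step 3), C3–OH is added (step 4), the benzyl groups are removed, one part is reduced at C4, and the two halves are joined by acid.
- Stereochemistry: C2 of both units comes from chiral ion-pair control in step 3. C3 comes from epoxidation anti to the C2 aryl group. The upper C4 comes from attack of ring B anti to the 3-hydroxyl of the flavan-4-yl cation.

Key step: step 3

Remark: flavonoid numbering is used (O1, C2, C3, C4, C4a, C5 to C8, C8a; ring B carbons primed).
Assumption: compound 1 is taken as a catalogue compound, and in step 3 whichever squaramide enantiomer gives the (2S)-chromene is used.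

**Step 1**
Reactants: 1 5-(benzyloxy)-2-bromophenol
Product: 3 5-(benzyloxy)-2-(trimethylsilyl)phenol, via aryl trimethylsilyl ether 2 (not isolated)
Conditions: (Me3Si)2NH, THF, 65 °C, evaporate; n-BuLi, THF, −78 °C to rt; aq. NH4Cl
Reagents that add atoms: hexamethyldisilazane, C[Si](C)(C)N[Si](C)(C)C
Why: O-silylation followed by bromine–lithium exchange triggers the anionic 1,3-shift of silicon from oxygen to carbon (retro-Brook rearrangement), driven by formation of the lithium phenoxide, and the benzyl ether is inert at −78 °C.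

**Step 2**
Reactants: 4 3,4,5-tris(benzyloxy)benzaldehyde; 3 5-(benzyloxy)-2-(trimethylsilyl)phenol
Product: 6 [5-(benzyloxy)-2-(trimethylsilyl)phenoxy][3,4,5-tris(benzyloxy)phenyl]methyl 2,2-dimethylpropanoate (racemic), via α-chlorobenzyl pivalate 5 (not isolated)
Conditions: 4, PivCl, ZnCl2 (2 mol %), CH2Cl2, 0 °C to rt; then added to 3/NaH, THF, −40 °C to 0 °C
Reagents that add atoms: pivaloyl chloride, CC(C)(C)C(=O)Cl
Why: ZnCl2-catalysed addition of the acyl chloride across the aldehyde gives the α-chloroalkyl ester, whose chloride is displaced at carbon by the phenoxide (Williamson-type etherification, as in the making of acyloxymethyl aryl ethers), the bulky pivalate shielding the acyl carbon; the new acetal centre is racemic and is erased in step 3.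

**Step 3**
Reactants: 6 [5-(benzyloxy)-2-(trimethylsilyl)phenoxy][3,4,5-tris(benzyloxy)phenyl]methyl 2,2-dimethylpropanoate; 7 ethoxyacetylene
Product: 8 (2S)-7-(benzyloxy)-4-ethoxy-2-[3,4,5-tris(benzyloxy)phenyl]-2H-chromene
Conditions: 7 (3 equiv), Me3SiOTf (10 mol %), 3-{[3,5-bis(trifluoromethyl)phenyl]amino}-4-({3,3-dimethyl-1-oxo-1-[2-(phenanthren-9-yl)pyrrolidin-1-yl]butan-2-yl}amino)cyclobut-3-ene-1,2-dione (12 mol %; the unlike diastereomer, enantiomer chosen for the C2 configuration of 8), tBuOMe, −78 °C; then Et3N
Reagents that add atoms: none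
Why: Proposed new method: the squaramide-bound silyl triflate silylates the pivalate carbonyl of 6 and expels trimethylsilyl pivalate, which leaves the (E)-aryloxycarbenium ion O1=C2 paired with the squaramide–triflate anion; the unsubstituted carbon of the ynol ether 7 attacks C2 (C2–C3 bond) to give an ethoxyketenium ion, and this acylates ring A at the silicon-bearing carbon C4a (C4–C4a bond) with release of Me3Si+ to triflate, so that the silyl triflate is regenerated and no protic acid is formed. The closest known reaction types are the Povarov reaction, its oxygen analogue of aryloxycarbenium ions with alkenes promoted by stoichiometric SnCl4, the enantioselective addition of π-nucleophiles to acetal-derived oxocarbenium ions under chiral hydrogen-bond-donor and silyl triflate co-catalysis, and the ipso-acylation of aryltrimethylsilanes. Ring C closes as the second stage of a stepwise cationic [4+2] addition of the 2-oxonia-diene C2=O1–C8a=C4a to the alkyne, by a six-membered electrophilic ipso-substitution (6-exo-dig at the C4=O+ bond of the ketenium ion, C3=C4 remaining in the ring). The only new stereocenter, C2, is set in the first C–C bond formation by the chiral anion complex, whose squaramide binds triflate and whose phenanthryl group stacks on one face of the planar cation, so that the alkyne enters from the open face. The step needs ionisation in the right sense, secured by pivalate being a far better leaving group and a poorer donor than the aryloxide; it needs closure at C4a and not at C8, at O1 or on ring B, secured by the ipso-directing silyl group para to the 7-benzyloxy group and by the six-membered transition state; and it needs the acid-labile enol ether 8 to survive, secured by the proton-free silicon relay and the amine quench.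

**Step 4**
Reactants: 8 (2S)-7-(benzyloxy)-4-ethoxy-2-[3,4,5-tris(benzyloxy)phenyl]-2H-chromene
Product: 10 (2R,3R)-7-(benzyloxy)-3-hydroxy-2-[3,4,5-tris(benzyloxy)phenyl]-2,3-dihydro-4H-chromen-4-one, via 3,4-epoxy-4-ethoxyflavan 9 (not isolated)
Conditions: dimethyldioxirane, acetone–CH2Cl2, −78 °C to −30 °C; then THF–H2O, PPTS (cat.), 0 °C
Reagents that add atoms: dimethyldioxirane, CC1(C)OO1; water, O
Why: Rubottom-type oxidation, in which the dioxirane epoxidises the enol ether on the face anti to the C2 aryl group and hydrolytic opening of the epoxy ether at C4 leaves the C3–O bond intact, so that the 3-hydroxyl is trans to the aryl group (3R) under non-basic conditions that do not enolise C3.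

**Step 5**
Reactants: 10 (2R,3R)-7-(benzyloxy)-3-hydroxy-2-[3,4,5-tris(benzyloxy)phenyl]-2,3-dihydro-4H-chromen-4-one
Product: 11 (2R,3R)-3,7-dihydroxy-2-(3,4,5-trihydroxyphenyl)-2,3-dihydro-4H-chromen-4-one ((+)-dihydrorobinetin)
Conditions: H2 (1 atm), Pd/C (10 wt %), THF–MeOH, rt
Reagents that add atoms: none
Why: Hydrogenolysis of the four aryl benzyl ethers is fast under these mild conditions, under which the conjugated ketone and the cyclic C2–O1 bond should survive and no stereocenter is touched.

**Step 6**
Reactants: 11 (+)-dihydrorobinetin (one fifth of the batch)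
Product: 12 (2R,3S,4R)-2-(3,4,5-trihydroxyphenyl)-3,4-dihydro-2H-chromene-3,4,7-triol (leucorobinetinidin)
Conditions: NaBH4, EtOH, 0 °C to rt, Ar; AcOH to pH 6
Reagents that add atoms: none
Why: Borohydride reduction of the aryl ketone should give mainly the 3,4-trans diol, as is usual for trans-dihydroflavonols, and the C4 configuration is in any case of no consequence because C4 is ionised in step 7, while C2 and C3 are untouched (the C3 descriptor changes from R to S only through the priority change).

**Step 7**
Reactants: 12 leucorobinetinidin; 11 (+)-dihydrorobinetin (4 equiv)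
Product: 13 (2R,3R)-3,7-dihydroxy-2-{3,4,5-trihydroxy-2-[(2R,3S,4S)-3,7-dihydroxy-2-(3,4,5-trihydroxyphenyl)-3,4-dihydro-2H-chromen-4-yl]phenyl}-2,3-dihydro-4H-chromen-4-one (target)
Conditions: 0.1 M aq. HCl–dioxane (1:1), 25 °C, Ar, dark; Sephadex LH-20 (EtOH)
Reagents that add atoms: none
Why: Acid-promoted loss of water from C4 of 12 gives a flavan-4-yl cation stabilised by O1 and the 7-hydroxyl, which alkylates ring B of 11 at C2′ (Friedel–Crafts alkylation; C2′ is ortho to 3′-OH and para to 5′-OH, C2′ and C6′ are equivalent, and ring A of 11 is deactivated by the C4 carbonyl), attack anti to the 3-hydroxyl of the half-chair cation giving the 3,4-trans (4S) bond, with the excess of 11 holding back self-condensation of 12.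

**Compound list**
1 | 5-(benzyloxy)-2-bromophenol | Oc1cc(OCc2ccccc2)ccc1Br | starting material
2 | [5-(benzyloxy)-2-bromophenoxy]trimethylsilane (not isolated) | C[Si](C)(C)Oc1cc(OCc2ccccc2)ccc1Br | intermediate
3 | 5-(benzyloxy)-2-(trimethylsilyl)phenol | Oc1cc(OCc2ccccc2)ccc1[Si](C)(C)C | intermediate
4 | 3,4,5-tris(benzyloxy)benzaldehyde | O=Cc1cc(OCc2ccccc2)c(OCc2ccccc2)c(OCc2ccccc2)c1 | starting material
5 | chloro[3,4,5-tris(benzyloxy)phenyl]methyl 2,2-dimethylpropanoate (racemic, not isolated) | CC(C)(C)C(=O)OC(Cl)c1cc(OCc2ccccc2)c(OCc2ccccc2)c(OCc2ccccc2)c1 | intermediate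
6 | [5-(benzyloxy)-2-(trimethylsilyl)phenoxy][3,4,5-tris(benzyloxy)phenyl]methyl 2,2-dimethylpropanoate (racemic) | CC(C)(C)C(=O)OC(Oc1cc(OCc2ccccc2)ccc1[Si](C)(C)C)c1cc(OCc2ccccc2)c(OCc2ccccc2)c(OCc2ccccc2)c1 | intermediate
7 | ethoxyacetylene (ethoxyethyne) | C#COCC | starting material
8 | (2S)-7-(benzyloxy)-4-ethoxy-2-[3,4,5-tris(benzyloxy)phenyl]-2H-chromene | CCOC1=C[C@@H](c2cc(OCc3ccccc3)c(OCc3ccccc3)c(OCc3ccccc3)c2)Oc2cc(OCc3ccccc3)ccc12 | intermediate
9 | (2R,3R,4S)-7-(benzyloxy)-3,4-epoxy-4-ethoxy-2-[3,4,5-tris(benzyloxy)phenyl]chromane, flavan numbering (not isolated) | CCO[C@@]12O[C@@H]1[C@@H](c1cc(OCc3ccccc3)c(OCc3ccccc3)c(OCc3ccccc3)c1)Oc1cc(OCc3ccccc3)ccc12 | intermediate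
10 | (2R,3R)-7-(benzyloxy)-3-hydroxy-2-[3,4,5-tris(benzyloxy)phenyl]-2,3-dihydro-4H-chromen-4-one | O=C1c2ccc(OCc3ccccc3)cc2O[C@H](c2cc(OCc3ccccc3)c(OCc3ccccc3)c(OCc3ccccc3)c2)[C@H]1O | intermediate
11 | (2R,3R)-3,7-dihydroxy-2-(3,4,5-trihydroxyphenyl)-2,3-dihydro-4H-chromen-4-one ((+)-dihydrorobinetin) | O=C1c2ccc(O)cc2O[C@H](c2cc(O)c(O)c(O)c2)[C@H]1O | intermediate
12 | (2R,3S,4R)-2-(3,4,5-trihydroxyphenyl)-3,4-dihydro-2H-chromene-3,4,7-triol (leucorobinetinidin) | O[C@@H]1c2ccc(O)cc2O[C@H](c2cc(O)c(O)c(O)c2)[C@H]1O | intermediate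
13 | (2R,3R)-3,7-dihydroxy-2-{3,4,5-trihydroxy-2-[(2R,3S,4S)-3,7-dihydroxy-2-(3,4,5-trihydroxyphenyl)-3,4-dihydro-2H-chromen-4-yl]phenyl}-2,3-dihydro-4H-chromen-4-one | O=C1c2ccc(O)cc2O[C@H](c2cc(O)c(O)c(O)c2[C@@H]2c3ccc(O)cc3O[C@H](c3cc(O)c(O)c(O)c3)[C@H]2O)[C@H]1O | target

**Totals**
Total step count: 7. Longest linear sequence: 7 steps (1 to 13 through 3, 6, 8, 10, 11 and 12).

**Steps most likely to fail**

Step 3. Enantiofacial control at C2 may be lost through a background pathway of unbound silyl triflate. The ketenium ion may be captured by O1 (oxetene formation and fragmentation to a cinnamate) or by ring B (five-membered closure), and the product enol ether may be consumed by further oxocarbenium ion. The fallback uses known chemistry, sets out from compound 4 and comes back at compound 10. Commercial 1-[4-(benzyloxy)-2-hydroxyphenyl]ethanone would be protected (MOMCl, iPr2NEt, CH2Cl2) as 1-[4-(benzyloxy)-2-(methoxymethoxy)phenyl]ethanone F1. Claisen–Schmidt condensation of it with 4 (KOH, EtOH) would give (E)-1-[4-(benzyloxy)-2-(methoxymethoxy)phenyl]-3-[3,4,5-tris(benzyloxy)phenyl]prop-2-en-1-one F2. Juliá–Colonna epoxidation (poly-L-leucine, urea–H2O2, DBU, THF) would give [(2R,3S)-3-[3,4,5-tris(benzyloxy)phenyl]oxiran-2-yl][4-(benzyloxy)-2-(methoxymethoxy)phenyl]methanone F3. HCl in MeOH–THF would then remove the methoxymethyl group and let the freed phenol open the epoxide at the benzylic carbon with inversion, closing ring C as the trans-dihydroflavonol 10.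

Step 7. Facial selectivity at C4 of the cation may be incomplete (attack syn to the 3-hydroxyl, giving the 4β bond), and the flavan-3,4-diol may condense with its own ring A. The fallback sets out from compounds 12 and 11 and comes back at compound 13. Compound 12 would be peracetylated (Ac2O, pyridine) to (2R,3R,4R)-3,4,7-triacetoxy-2-(3,4,5-triacetoxyphenyl)chromane F4 (the hexa-O-acetate of 12; the C3 descriptor changes only through the priority change), in which rings A and B are deactivated against self-condensation. With BF3·OEt2 in dioxane and 11 (3 equiv), the trans 3-acetoxy group should displace the 4-acetate as a cis-fused acetoxonium ion on the β face, so that ring B of 11 must enter from the α face. This would give the 3,7,3′,4′,5′-penta-O-acetate (upper unit) of the target F5. Acid methanolysis (AcCl in MeOH, rt) would then free 13 without base.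

Step 2. The phenoxide may attack the acyl carbon instead of the chlorinated carbon, formation of the α-chloro ester may be incomplete, and the acylal may hydrolyse during purification. The fallback sets out from compound 3 and comes back at compound 6. Acylation of 3 with commercial 3,4,5-tris(benzyloxy)benzoyl chloride (Et3N, DMAP, CH2Cl2) would give 5-(benzyloxy)-2-(trimethylsilyl)phenyl 3,4,5-tris(benzyloxy)benzoate F6. Reductive acylation of this ester (iBu2AlH, CH2Cl2, −78 °C; then pivalic anhydride, pyridine, DMAP, −78 °C to 0 °C) would trap the aluminium hemiacetal as the pivalate 6.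

**Further compounds**
F1 | step 3 | 1-[4-(benzyloxy)-2-(methoxymethoxy)phenyl]ethanone | CC(=O)c1ccc(OCc2ccccc2)cc1OCOC
F2 | step 3 | (E)-1-[4-(benzyloxy)-2-(methoxymethoxy)phenyl]-3-[3,4,5-tris(benzyloxy)phenyl]prop-2-en-1-one | O=C(/C=C/c1cc(OCc2ccccc2)c(OCc2ccccc2)c(OCc2ccccc2)c1)c1ccc(OCc2ccccc2)cc1OCOC
F3 | step 3 | [(2R,3S)-3-[3,4,5-tris(benzyloxy)phenyl]oxiran-2-yl][4-(benzyloxy)-2-(methoxymethoxy)phenyl]methanone | O=C([C@@H]1O[C@H]1c1cc(OCc2ccccc2)c(OCc2ccccc2)c(OCc2ccccc2)c1)c1ccc(OCc2ccccc2)cc1OCOC
F4 | step 7 | (2R,3R,4R)-3,4,7-triacetoxy-2-(3,4,5-triacetoxyphenyl)chromane (hexa-O-acetate of 12) | CC(=O)O[C@@H]1c2ccc(OC(C)=O)cc2O[C@H](c2cc(OC(C)=O)c(OC(C)=O)c(OC(C)=O)c2)[C@H]1OC(C)=O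
F5 | step 7 | 3,7,3′,4′,5′-penta-O-acetate (upper unit) of 13 | O=C1c2ccc(O)cc2O[C@H](c2cc(O)c(O)c(O)c2[C@@H]2c3ccc(OC(C)=O)cc3O[C@H](c3cc(OC(C)=O)c(OC(C)=O)c(OC(C)=O)c3)[C@H]2OC(C)=O)[C@H]1O
F6 | step 2 | 5-(benzyloxy)-2-(trimethylsilyl)phenyl 3,4,5-tris(benzyloxy)benzoate | O=C(Oc1cc(OCc2ccccc2)ccc1[Si](C)(C)C)c1cc(OCc2ccccc2)c(OCc2ccccc2)c(OCc2ccccc2)c1
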